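**Retrosynthetic overview**
- The strategy rests on the C2–O–C(=O)–aryl unit. The 4-hydroxy-3,5-dimethoxybenzoate sits on the homobenzylic carbon C2, anti to the free benzylic C1–OH on the 4-hydroxy-2-methoxyphenyl ring, and is read as a ketone C2–C(=O)–aryl into which one oxygen has been inserted.
- Aryl–prenyl C–C bond ⇒ aryl bromide by Stille coupling, placed after all peracid chemistry; C2–O ester ⇒ Baeyer–Villiger oxidation of a syn β-silyloxy aryl ketone with retention at C2.
- C1–C2 bond ⇒ reagent-controlled syn-aldol of a 1,3-diarylpropan-1-one with 4-formyl-3-methoxyphenyl pivalate; the ketone ⇒ Claisen–Schmidt condensation and 1,4-reduction.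
- No ring is formed: the three benzene rings are bought and joined first as the chalcone (two rings), then by the aldol (third ring).
- End game: methanolysis of the three aryl pivalates with the C1 silyl ether still on, then buffered desilylation.

Key step: step 5

Assumption: the Z-enol diisopinocampheylborinate is taken to attack the aldehyde on the same face as allyl- and crotyl-diisopinocampheylboranes of the same pinene series, so the reagent from (−)-α-pinene should give Re-face attack and the (2R,3R) aldol; an MTPA ester analysis of a first small batch would check this, and the reagent from (+)-α-pinene would be used if the sense were the reverse.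

**Step 1**
Reactants: 1 acetosyringone; 2 3-bromo-4-hydroxybenzaldehyde
Product: 4 (E)-3-(3-bromo-4-hydroxyphenyl)-1-(4-hydroxy-3,5-dimethoxyphenyl)prop-2-en-1-one, via beta-hydroxy ketone 3 (not isolated)
Conditions: dry HCl (g), EtOH, 0 °C → rt
Reagents that add atoms: none
Why: Acid-catalysed Claisen–Schmidt condensation, in which the enol of the methyl ketone adds to the protonated non-enolisable aldehyde and the aldol 3 loses water to the conjugated E-enone, acid being used because base would turn both phenols into deactivating phenoxides.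

**Step 2**
Reactants: 4 (E)-chalcone with two free phenols
Product: 5 (E)-chalcone bis-pivalate
Conditions: PivCl (2.5 equiv), Et3N, DMAP (cat.), CH2Cl2, 0 → 40 °C
Reagents that add atoms: pivaloyl chloride, CC(C)(C)C(=O)Cl
Why: DMAP-catalysed acylation of both phenols should give aryl pivalates that carry no acidic C–H, survive boron enolisation and peracid, and make the syringyl ring electron-poor for the later oxygen insertion.

**Step 3**
Reactants: 5 (E)-chalcone bis-pivalate
Product: 6 2-bromo-4-[3-(3,5-dimethoxy-4-pivaloyloxyphenyl)-3-oxopropyl]phenyl pivalate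
Conditions: H2 (1 atm), RhCl(PPh3)3 (5 mol %), toluene–EtOH, 40 °C
Reagents that add atoms: none
Why: Homogeneous hydrogenation with RhCl(PPh3)3 should saturate the disubstituted enone C=C while leaving the aryl ketone, the esters and the aryl bromide, which a heterogeneous palladium catalyst would endanger.

**Step 4**
Reactants: 7 4-hydroxy-2-methoxybenzaldehyde
Product: 8 4-formyl-3-methoxyphenyl pivalate
Conditions: PivCl, Et3N, DMAP (cat.), CH2Cl2, 0 °C → rt
Reagents that add atoms: pivaloyl chloride, CC(C)(C)C(=O)Cl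
Why: Phenol acylation removes the para oxygen donor that would deaden the aldehyde and offers no acidic site to the boron triflate and amine of the next step.

**Step 5**
Reactants: 6 dihydrochalcone bis-pivalate; 8 4-formyl-3-methoxyphenyl pivalate
Product: 11 (2R,3R)-syn aldol (beta-hydroxy aryl ketone), via Z-enol diisopinocampheylborinate 9 (not isolated), via boron aldolate 10 (not isolated)
Conditions: (Ipc)2BOTf [from (−)-α-pinene, 1.5 equiv], i-Pr2NEt, CH2Cl2, −78 °C; then 8, −78 → −20 °C; then pH 7 buffer, MeOH, 30% H2O2, 0 °C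
Reagents that add atoms: none
Why: The boron triflate and the hindered amine should enolise aryl ketone 6 to the Z-(O)-enol borinate 9, because allylic 1,3-strain between the aryl group and the benzylic substituent disfavours the E isomer. Enolate 9 then adds to aldehyde 8 through a closed six-membered chair transition state of the Zimmerman–Traxler type with the aldehyde aryl group equatorial, which forms the future C1–C2 bond, joins all three arene units and gives the syn aldol; no ring is closed. The closest known reaction type is the syn-selective aldol of Z-enol diisopinocampheylborinates of ethyl and aryl ketones with aldehydes. Of the two new stereocentres, the relative configuration follows from the Z geometry and the chair, and the absolute configuration from the isopinocampheyl ligands on boron, which should favour the chair with Re-face attack on the aldehyde and so give (2R,3R). The step needs syn diastereoselectivity and enantioface selectivity; the first is secured by the clean Z-enolisation of the aryl ketone, the second by the chiral ligands, and the pivalate on 8 raises the electrophilicity of the otherwise electron-rich ortho-substituted aldehyde. The short pH 7 peroxide work-up at 0 °C should free the aldol from boron without retro-aldol or pivalate loss, and crystallisation of 11 should raise its enantiomeric purity.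

**Step 6**
Reactants: 11 (2R,3R)-syn aldol
Product: 12 (2R,3R)-3-O-tert-butyldimethylsilyl ether of the aldol
Conditions: TBSOTf, 2,6-lutidine, CH2Cl2, −78 °C
Reagents that add atoms: tert-butyldimethylsilyl triflate, CC(C)(C)[Si](C)(C)OS(=O)(=O)C(F)(F)F
Why: Silylation of the hindered benzylic alcohol with the silyl triflate and a non-nucleophilic base at low temperature should block retro-aldol cleavage and the later acyl shift between the two oxygens without touching either stereocentre.

**Step 7**
Reactants: 12 silylated aldol ketone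
Product: 13 (1S,2R)-3-(3-bromo-4-pivaloyloxyphenyl)-1-(tert-butyldimethylsilyloxy)-1-(2-methoxy-4-pivaloyloxyphenyl)propan-2-yl 3,5-dimethoxy-4-pivaloyloxybenzoate
Conditions: CF3CO3H [from urea–H2O2 and (CF3CO)2O], Na2HPO4, CH2Cl2, 0 °C → rt
Reagents that add atoms: trifluoroperacetic acid, OOC(=O)C(F)(F)F (made in the flask from urea–hydrogen peroxide, NC(N)=O.OO, and trifluoroacetic anhydride)
Why: Baeyer–Villiger oxidation, in which the secondary carbon C2 of the Criegee adduct should migrate to oxygen anti-periplanar to the O–O bond with retention (the ketone 2R,3R becomes the ester 1S,2R by renumbering and priority change only), while aryl migration is disfavoured because the ring has only a twisted pivaloyloxy group para and two methoxy groups meta to the migrating carbon; the phosphate buffer protects the silyl ether and the molecule holds no alkene at this stage.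

**Step 8**
Reactants: 13 aryl bromide with the C2 ester in place; 14 tributyl(3-methylbut-2-enyl)stannane
Product: 15 fully protected eryvarinol B (three aryl pivalates and the C1 silyl ether)
Conditions: Pd(PPh3)4 (5 mol %), degassed DMF, 95 °C
Reagents that add atoms: none
Why: Stille coupling, in which oxidative addition of zerovalent palladium into the aryl C–Br bond, transfer of the allylic group from tin and reductive elimination at the less substituted allyl terminus should give the linear 3-methylbut-2-enyl arene under neutral conditions that leave the esters and the silyl ether alone; the crude product is checked for the 1,1-dimethylallyl isomer.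

**Step 9**
Reactants: 15 fully protected eryvarinol B
Product: 16 C1-O-silyl eryvarinol B (three free phenols)
Conditions: K2CO3, degassed MeOH–THF, 0 °C → rt; then pH 7 buffer
Reagents that add atoms: none
Why: Base-mediated transesterification should cleave the three aryl pivalates, which have phenoxide leaving groups, much faster than the hindered secondary alkyl benzoate at C2, which is further deactivated once its para oxygen becomes a phenoxide, and the silyl ether on C1 leaves no neighbouring hydroxyl for a 1,2-acyl shift.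

**Step 10**
Reactants: 16 C1-O-silyl eryvarinol B
Product: 17 eryvarinol B
Conditions: Bu4NF–AcOH (1:1), THF, 0 °C → rt; pH 7 work-up
Reagents that add atoms: none
Why: Fluoride-mediated desilylation buffered with acetic acid should free the C1 hydroxyl while keeping the medium too weakly basic for acyl migration and too weakly acidic for ionisation of the p-hydroxybenzylic alcohol, so that neither stereocentre is touched.

**Compound list**
1 | acetosyringone, 1-(4-hydroxy-3,5-dimethoxyphenyl)ethanone | CC(=O)c1cc(OC)c(O)c(OC)c1 | starting material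
2 | 3-bromo-4-hydroxybenzaldehyde | O=Cc1ccc(O)c(Br)c1 | starting material
3 | 3-(3-bromo-4-hydroxyphenyl)-3-hydroxy-1-(4-hydroxy-3,5-dimethoxyphenyl)propan-1-one (racemic, not isolated) | O=C(CC(O)c1ccc(O)c(Br)c1)c1cc(OC)c(O)c(OC)c1 | intermediate
4 | (E)-3-(3-bromo-4-hydroxyphenyl)-1-(4-hydroxy-3,5-dimethoxyphenyl)prop-2-en-1-one | O=C(/C=C/c1ccc(O)c(Br)c1)c1cc(OC)c(O)c(OC)c1 | intermediate
5 | 2-bromo-4-[(E)-3-(3,5-dimethoxy-4-pivaloyloxyphenyl)-3-oxoprop-1-enyl]phenyl pivalate | CC(C)(C)C(=O)Oc1ccc(/C=C/C(=O)c2cc(OC)c(OC(=O)C(C)(C)C)c(OC)c2)cc1Br | intermediate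
6 | 2-bromo-4-[3-(3,5-dimethoxy-4-pivaloyloxyphenyl)-3-oxopropyl]phenyl pivalate | CC(C)(C)C(=O)Oc1ccc(CCC(=O)c2cc(OC)c(OC(=O)C(C)(C)C)c(OC)c2)cc1Br | intermediate
7 | 4-hydroxy-2-methoxybenzaldehyde | COc1cc(O)ccc1C=O | starting material
8 | 4-formyl-3-methoxyphenyl pivalate | COc1cc(OC(=O)C(C)(C)C)ccc1C=O | intermediate
9 | Z-enol diisopinocampheylborinate of 6 (isopinocampheyl groups from (−)-α-pinene; not isolated) | CC(C)(C)C(=O)Oc1ccc(C/C=C(\OB([C@H]2C[C@H]3C[C@@H]([C@@H]2C)C3(C)C)[C@H]2C[C@H]3C[C@@H]([C@@H]2C)C3(C)C)c2cc(OC)c(OC(=O)C(C)(C)C)c(OC)c2)cc1Br | intermediate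
10 | O-diisopinocampheylboryl aldolate of 11 (not isolated) | COc1cc(OC(=O)C(C)(C)C)ccc1[C@H](OB([C@H]1C[C@H]2C[C@@H]([C@@H]1C)C2(C)C)[C@H]1C[C@H]2C[C@@H]([C@@H]1C)C2(C)C)[C@@H](Cc1ccc(OC(=O)C(C)(C)C)c(Br)c1)C(=O)c1cc(OC)c(OC(=O)C(C)(C)C)c(OC)c1 | intermediate
11 | (2R,3R)-2-(3-bromo-4-pivaloyloxybenzyl)-3-hydroxy-3-(2-methoxy-4-pivaloyloxyphenyl)-1-(3,5-dimethoxy-4-pivaloyloxyphenyl)propan-1-one | COc1cc(OC(=O)C(C)(C)C)ccc1[C@H](O)[C@@H](Cc1ccc(OC(=O)C(C)(C)C)c(Br)c1)C(=O)c1cc(OC)c(OC(=O)C(C)(C)C)c(OC)c1 | intermediate
12 | (2R,3R)-2-(3-bromo-4-pivaloyloxybenzyl)-3-(tert-butyldimethylsilyloxy)-3-(2-methoxy-4-pivaloyloxyphenyl)-1-(3,5-dimethoxy-4-pivaloyloxyphenyl)propan-1-one | COc1cc(OC(=O)C(C)(C)C)ccc1[C@H](O[Si](C)(C)C(C)(C)C)[C@@H](Cc1ccc(OC(=O)C(C)(C)C)c(Br)c1)C(=O)c1cc(OC)c(OC(=O)C(C)(C)C)c(OC)c1 | intermediate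
13 | (1S,2R)-3-(3-bromo-4-pivaloyloxyphenyl)-1-(tert-butyldimethylsilyloxy)-1-(2-methoxy-4-pivaloyloxyphenyl)propan-2-yl 3,5-dimethoxy-4-pivaloyloxybenzoate | COc1cc(OC(=O)C(C)(C)C)ccc1[C@H](O[Si](C)(C)C(C)(C)C)[C@@H](Cc1ccc(OC(=O)C(C)(C)C)c(Br)c1)OC(=O)c1cc(OC)c(OC(=O)C(C)(C)C)c(OC)c1 | intermediate
14 | tributyl(3-methylbut-2-enyl)stannane | CCCC[Sn](CCCC)(CCCC)CC=C(C)C | starting material
15 | (1S,2R)-1-(tert-butyldimethylsilyloxy)-1-(2-methoxy-4-pivaloyloxyphenyl)-3-[3-(3-methylbut-2-enyl)-4-pivaloyloxyphenyl]propan-2-yl 3,5-dimethoxy-4-pivaloyloxybenzoate | COc1cc(OC(=O)C(C)(C)C)ccc1[C@H](O[Si](C)(C)C(C)(C)C)[C@@H](Cc1ccc(OC(=O)C(C)(C)C)c(CC=C(C)C)c1)OC(=O)c1cc(OC)c(OC(=O)C(C)(C)C)c(OC)c1 | intermediate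
16 | (1S,2R)-1-(tert-butyldimethylsilyloxy)-1-(4-hydroxy-2-methoxyphenyl)-3-[4-hydroxy-3-(3-methylbut-2-enyl)phenyl]propan-2-yl 4-hydroxy-3,5-dimethoxybenzoate | COc1cc(O)ccc1[C@H](O[Si](C)(C)C(C)(C)C)[C@@H](Cc1ccc(O)c(CC=C(C)C)c1)OC(=O)c1cc(OC)c(O)c(OC)c1 | intermediate
17 | eryvarinol B, (1S,2R)-1-hydroxy-1-(4-hydroxy-2-methoxyphenyl)-3-[4-hydroxy-3-(3-methylbut-2-enyl)phenyl]propan-2-yl 4-hydroxy-3,5-dimethoxybenzoate | COc1cc(O)ccc1[C@H](O)[C@@H](Cc1ccc(O)c(CC=C(C)C)c1)OC(=O)c1cc(OC)c(O)c(OC)c1 | target

**Step count**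
Total: 10 steps. Longest linear sequence: 9 steps (steps 1, 2, 3, 5, 6, 7, 8, 9, 10 from 1 and 2); step 4 is a one-step side branch.

**Steps most likely to fail**

Step 7 (oxygen insertion). The aryl ring may migrate in place of C2, the hindered ketone may fail to add the peracid, or the methoxy-arene may be oxidised. The fallback sets out from 8 and comes back at 13; it makes the C2–O bond from an epoxide and the ester by acylation, with no oxygen insertion. CH2=CHMgBr is added to 8 (THF, −78 °C) to give racemic 4-(1-hydroxyprop-2-enyl)-3-methoxyphenyl pivalate F1. A Sharpless kinetic resolution (Ti(OiPr)4, L-(+)-diisopropyl tartrate, t-BuOOH 0.55 equiv, 4 Å sieves, CH2Cl2, −20 °C) should epoxidise the (R)-enantiomer selectively to the erythro epoxy alcohol 4-[(S)-hydroxy((R)-oxiran-2-yl)methyl]-3-methoxyphenyl pivalate F2, which already holds the anti C1/C2 relationship. Silylation (TBSCl, imidazole, DMF) gives the silyl ether F3. 2-Bromo-4-iodophenol is pivaloylated to 2-bromo-4-iodophenyl pivalate F4, and iodine–magnesium exchange (i-PrMgCl·LiCl, THF, −40 °C) gives (3-bromo-4-pivaloyloxyphenyl)magnesium chloride F5. CuI-catalysed opening of F3 at its CH2 terminus by F5 gives the C2 alcohol F6. Steglich esterification (EDC·HCl, DMAP, CH2Cl2) of F6 with 3,5-dimethoxy-4-pivaloyloxybenzoic acid F7 (from syringic acid, PivCl and pyridine, aqueous work-up) gives 13.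

Step 5 (asymmetric aldol). The isopinocampheyl ligands may discriminate poorly between the two aldehyde faces, or the hindered enol borinate may add slowly to the ortho-substituted aldehyde. The fallback sets out from 6 and 8 and comes back at 11; enantiopurity then comes from resolution and not from the reagent. Enolisation of 6 with n-Bu2BOTf and i-Pr2NEt (CH2Cl2, −78 °C) to the Z-enol dibutylborinate F8, addition to 8 and the same buffered peroxide work-up should give the syn aldol as the racemate, that is 11 together with its (2S,3S)-enantiomer F9. The two are separated by preparative chromatography on a chiral stationary phase (amylose tris(3,5-dimethylphenylcarbamate)), and 11 goes on to step 6.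

Step 8 (prenylation). The prenyl group may be transferred through its tertiary terminus to give the 1,1-dimethylallyl arene, or oxidative addition next to the ortho pivalate may be slow. The fallback sets out from 13 and comes back at 15. Stille coupling of 13 with allyltributylstannane (Pd(PPh3)4, DMF, 95 °C), in which both allyl termini are the same, gives the 3-allyl arene F10. Cross-metathesis of F10 with an excess of 2-methylbut-2-ene (second-generation Grubbs catalyst, CH2Cl2, 40 °C) turns the allyl group into the 3-methylbut-2-enyl group of 15.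

**Further compounds**
F1 | step 7 | 4-(1-hydroxyprop-2-enyl)-3-methoxyphenyl pivalate (racemic) | COc1cc(OC(=O)C(C)(C)C)ccc1C(O)C=C
F2 | step 7 | 4-[(S)-hydroxy((R)-oxiran-2-yl)methyl]-3-methoxyphenyl pivalate | COc1cc(OC(=O)C(C)(C)C)ccc1[C@H](O)[C@@H]1OC1
F3 | step 7 | 4-[(S)-(tert-butyldimethylsilyloxy)((R)-oxiran-2-yl)methyl]-3-methoxyphenyl pivalate | COc1cc(OC(=O)C(C)(C)C)ccc1[C@H](O[Si](C)(C)C(C)(C)C)[C@@H]1OC1
F4 | step 7 | 2-bromo-4-iodophenyl pivalate | CC(C)(C)C(=O)Oc1ccc(I)cc1Br
F5 | step 7 | (3-bromo-4-pivaloyloxyphenyl)magnesium chloride | CC(C)(C)C(=O)Oc1ccc([Mg]Cl)cc1Br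
F6 | step 7 | 2-bromo-4-[(2R,3S)-3-(tert-butyldimethylsilyloxy)-2-hydroxy-3-(2-methoxy-4-pivaloyloxyphenyl)propyl]phenyl pivalate | COc1cc(OC(=O)C(C)(C)C)ccc1[C@H](O[Si](C)(C)C(C)(C)C)[C@@H](Cc1ccc(OC(=O)C(C)(C)C)c(Br)c1)O
F7 | step 7 | 3,5-dimethoxy-4-pivaloyloxybenzoic acid | COc1cc(C(=O)O)cc(OC)c1OC(=O)C(C)(C)C
F8 | step 5 | Z-enol dibutylborinate of 6 | CCCCB(CCCC)O/C(=C\Cc1ccc(OC(=O)C(C)(C)C)c(Br)c1)c1cc(OC)c(OC(=O)C(C)(C)C)c(OC)c1
F9 | step 5 | (2S,3S)-enantiomer of aldol 11 | COc1cc(OC(=O)C(C)(C)C)ccc1[C@@H](O)[C@H](Cc1ccc(OC(=O)C(C)(C)C)c(Br)c1)C(=O)c1cc(OC)c(OC(=O)C(C)(C)C)c(OC)c1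
F10 | step 8 | (1S,2R)-3-(3-allyl-4-pivaloyloxyphenyl)-1-(tert-butyldimethylsilyloxy)-1-(2-methoxy-4-pivaloyloxyphenyl)propan-2-yl 3,5-dimethoxy-4-pivaloyloxybenzoate | COc1cc(OC(=O)C(C)(C)C)ccc1[C@H](O[Si](C)(C)C(C)(C)C)[C@@H](Cc1ccc(OC(=O)C(C)(C)C)c(CC=C)c1)OC(=O)c1cc(OC)c(OC(=O)C(C)(C)C)c(OC)c1
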